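**Strategy.** Atom numbers follow the isochromene core (C1–C8a; C2′–C6′ for the lactone). The carbocycle C4a–C5–C6–C7–C8–C8a is cut at C6–C7 and at C8–C8a. Three features are exploited: C6 is an acyl carbon, C8 lies beta to both carbonyl groups on C3′, and O7 is cis to C3′, so that C7 and C8 can arrive as the enol-ether edge of a 3-acyl-5-methyl-2-oxyfuran (a temporary γ-lactone). In one operation the γ-carbon of this furan is acylated by an open-chain α-chloro enynoyl unit and the γ-dienolate of that unit closes onto C8, a formal [4+2] annulation. The pyran ring and the six-membered lactone are made last from a masked C1 aldehyde and the alkyne.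

Key step: step 9

Assumption: C3′ lies between two carbonyl groups and is configurationally labile (enol), so the (3′R) epimer drawn is taken as the thermodynamic one, and the six-membered 2,4-dioxo lactone is taken as the thermodynamic sink of the 3-acyl γ-lactone once the C6′ hydroxyl is free.

**Step 1**
Reactants: 1 (S)-2-methylbutan-1-ol; 2 2-(triphenylphosphoranylidene)propanal
Product: 4 (2E,4S)-2,4-dimethylhex-2-enal, via (S)-2-methylbutanal 3 (not isolated)
Conditions: TEMPO (10 mol%), PhI(OAc)2, CH2Cl2, rt; then 2, 40 °C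
Reagents that add atoms: none
Why: The non-basic TEMPO/PhI(OAc)2 oxidation should give the epimerisable α-branched aldehyde without loss of the (S) centre, and the stabilised ylide should trap it at once in an E-selective Wittig reaction.

**Step 2**
Reactants: 4 (2E,4S)-2,4-dimethylhex-2-enal; 5 diethyl [3-(trimethylsilyl)prop-2-yn-1-yl]phosphonate
Product: 7 (3E,5E,7S)-5,7-dimethylnona-3,5-dien-1-yne, via silylated dienyne 6 (not isolated)
Conditions: LiN(SiMe3)2, THF, −78 → 0 °C; then K2CO3 (cat.), MeOH, rt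
Reagents that add atoms: none
Why: Horner–Wadsworth–Emmons olefination with the propargylic phosphonate anion should give the (E)-enyne, and methanolysis of the alkynyl silane then frees the terminal alkyne.

**Step 3**
Reactants: 8 methyl 3,3-dimethoxypropanoate
Product: 9 N,3,3-trimethoxy-N-methylpropanamide
Conditions: MeNHOMe·HCl, iPrMgCl, THF, −20 °C
Reagents that add atoms: N,O-dimethylhydroxylamine hydrochloride CNOC.Cl
Why: Aminolysis of the ester by the magnesium amide (Weinreb amide formation) should proceed cleanly because the acetal is inert to base.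

**Step 4**
Reactants: 7 (3E,5E,7S)-5,7-dimethylnona-3,5-dien-1-yne; 9 N,3,3-trimethoxy-N-methylpropanamide
Product: 10 (6E,8E,10S)-1,1-dimethoxy-8,10-dimethyldodeca-6,8-dien-4-yn-3-one
Conditions: n-BuLi, THF, −78 °C; then 9, −78 → 0 °C; aq. NH4Cl
Reagents that add atoms: none
Why: Acylation of the lithium acetylide by the Weinreb amide should stop at the ynone because the chelated tetrahedral adduct survives until work-up (Weinreb ketone synthesis).

**Step 5**
Reactants: 10 (6E,8E,10S)-1,1-dimethoxy-8,10-dimethyldodeca-6,8-dien-4-yn-3-one; 11 triethyl 2-chloro-2-phosphonoacetate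
Product: 12 ethyl (6E,8E,10S)-2-chloro-3-(2,2-dimethoxyethyl)-8,10-dimethyldodeca-2,6,8-trien-4-ynoate (2E/2Z mixture)
Conditions: NaH, THF, 0 °C; then 10, 0 °C → rt
Reagents that add atoms: none
Why: Horner–Wadsworth–Emmons olefination of the reactive ynone carbonyl should install C5 with its chlorine and C6; either alkene geometry serves, since the later γ-deprotonation leads to one common dienolate.

**Step 6**
Reactants: 12 ethyl (6E,8E,10S)-2-chloro-3-(2,2-dimethoxyethyl)-8,10-dimethyldodeca-2,6,8-trien-4-ynoate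
Product: 13 potassium (6E,8E,10S)-2-chloro-3-(2,2-dimethoxyethyl)-8,10-dimethyldodeca-2,6,8-trien-4-ynoate
Conditions: KOSiMe3, THF, rt
Reagents that add atoms: potassium trimethylsilanolate C[Si](C)(C)[O-].[K+]
Why: Anhydrous ester cleavage by silanolate (acyl substitution, then silyl transfer to ethoxide) should give the carboxylate salt directly, so that no free acid is formed next to the acid-labile acetal.

**Step 7**
Reactants: 14 (S)-3-hydroxybutanoic acid
Product: 16 (S)-3-(tert-butyldimethylsilyloxy)butanoic acid, via bis-silyl compound 15 (not isolated)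
Conditions: TBSCl, imidazole, DMF, rt; then AcOH, THF/H2O, rt
Reagents that add atoms: tert-butyldimethylsilyl chloride CC(C)(C)[Si](C)(C)Cl
Why: Silylation of both hydroxyl groups followed by selective hydrolysis of the labile silyl ester should leave the secondary silyl ether (standard protection).

**Step 8**
Reactants: 16 (S)-3-(tert-butyldimethylsilyloxy)butanoic acid; 17 α-angelica lactone (5-methylfuran-2(3H)-one)
Product: 20 3-[(3S)-3-(tert-butyldimethylsilyloxy)butanoyl]-5-methylfuran-2(3H)-one (drawn as its 2-hydroxyfuran tautomer), via acid chloride 18 (not isolated), via 2-furyl ester 19 (not isolated)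
Conditions: (COCl)2, DMF (cat.), CH2Cl2, 0 °C; then 17, Et3N, 0 °C; then DMAP (20 mol%), rt
Reagents that add atoms: none
Why: O-Acylation of the furanone enol gives the 2-furyl ester, and DMAP-catalysed O-to-C acyl migration (Steglich-type rearrangement) to the free α-carbon should funnel into the stabilised 1,3-dicarbonyl enol.

**Step 9**
Reactants: 13 potassium (6E,8E,10S)-2-chloro-3-(2,2-dimethoxyethyl)-8,10-dimethyldodeca-2,6,8-trien-4-ynoate; 20 3-[(3S)-3-(tert-butyldimethylsilyloxy)butanoyl]-5-methylfuran-2(3H)-one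
Product: 24 (3aR,7aS)-3-[(3S)-3-(tert-butyldimethylsilyloxy)butanoyl]-6-chloro-4-(dimethoxymethyl)-5-[(3E,5E,7S)-5,7-dimethylnona-3,5-dien-1-yn-1-yl]-7a-methyl-3a,4-dihydro-1-benzofuran-2,7(3H,7aH)-dione (epimers at C3 and C4), via acid chloride 21 (not isolated), via 2-furyl ester 22 (not isolated), via 5-acylbutenolide 23 (not isolated)
Conditions: (COCl)2, CH2Cl2, 0 °C, evaporate; then 20, iPr2NEt, HyperBTM (20 mol%), CH2Cl2, −20 °C → rt
Reagents that add atoms: none
Why: Proposed new method: the carboxylate is turned into acid chloride 21, which O-acylates the acidic enol 20 to the 2-furyl ester 22; the chiral isothiourea then carries the acyl group as an acyl isothiouronium/furan-2-olate ion pair, and since the α-carbon (C3′) already bears an acyl group, O- and α-acylation remain reversible while attack through the γ-carbon (C7) gives butenolide 23, whose γ-CH2 (C8a) is deprotonated to a dienolate that adds to the doubly activated C8 in an irreversible 6-(enolendo)-exo-trig vinylogous Michael closure of the carbocycle. The closest known reaction types are the Lewis-base-catalysed O-to-C acyl (Steglich-type) transfer of furanyl enol carbonates, the [4+2] annulations of ammonium dienolates derived from vinylketenes, and the acylation–cyclialkylation of alkenes by arylacetyl chlorides that gives 2-tetralones. C7 is set by the catalyst-bound acyl cation, which should shield one face of the planar furanolate (the catalyst enantiomer is to be chosen for 7S; the remote C6′ centre makes the two outcomes separable diastereomers), and C8 follows from C7 because the six-membered ring can only close cis on the butenolide. C8a and C3′ form without control, which is harmless because C8a becomes sp2 in step 10 and C3′ is enolisable. The regioselectivity needed is C8a over every other carbon, and it is secured because the only acidic γ-hydrogens of the enoyl unit sit on C8a while the alkynyl arm offers no nucleophilic carbon.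

**Step 10**
Reactants: 24 (3aR,7aS)-3-[(3S)-3-(tert-butyldimethylsilyloxy)butanoyl]-6-chloro-4-(dimethoxymethyl)-5-[(3E,5E,7S)-5,7-dimethylnona-3,5-dien-1-yn-1-yl]-7a-methyl-3a,4-dihydro-1-benzofuran-2,7(3H,7aH)-dione
Product: 27 (7S,8S)-5-chloro-3-[(1E,3E,5S)-3,5-dimethylhepta-1,3-dien-1-yl]-7-hydroxy-7-methyl-8-[(3R,6S)-6-methyl-2,4-dioxooxan-3-yl]-7,8-dihydro-6H-isochromen-6-one, via hydroxymethylidene enol 25 (not isolated), via hydroxy γ-lactone 26 (not isolated)
Conditions: 48% aq. HF, MeCN, 0 °C → rt; then Et3N, THF, 40 °C; pH 5 buffer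
Reagents that add atoms: water O
Why: Aqueous HF should remove the silyl ether and hydrolyse the acetal to the aldehyde, which rests as the vinylogous acid 25; under Et3N its enolate oxygen should add 6-endo-dig to the δ-carbon of the ynenone (oxa-Michael cycloisomerisation) to give pyran 26, and the freed C6′ hydroxyl should then transpose the lactone (intramolecular transesterification) because the six-membered 1,3-dione is the stronger acid and is drained as its ammonium enolate, while C7, C8 and C6′ are untouched and C3′ settles thermodynamically.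

**Compound list**
1 | (S)-2-methylbutan-1-ol | CC[C@H](C)CO | starting material
2 | 2-(triphenylphosphoranylidene)propanal | CC(C=O)=P(c1ccccc1)(c1ccccc1)c1ccccc1 | starting material
3 | (S)-2-methylbutanal | CC[C@H](C)C=O | intermediate
4 | (2E,4S)-2,4-dimethylhex-2-enal | CC[C@H](C)/C=C(C)/C=O | intermediate
5 | diethyl [3-(trimethylsilyl)prop-2-yn-1-yl]phosphonate | CCOP(=O)(CC#C[Si](C)(C)C)OCC | starting material
6 | trimethyl[(3E,5E,7S)-5,7-dimethylnona-3,5-dien-1-yn-1-yl]silane | CC[C@H](C)/C=C(C)/C=C/C#C[Si](C)(C)C | intermediate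
7 | (3E,5E,7S)-5,7-dimethylnona-3,5-dien-1-yne | CC[C@H](C)/C=C(C)/C=C/C#C | intermediate
8 | methyl 3,3-dimethoxypropanoate | COC(=O)CC(OC)OC | starting material
9 | N,3,3-trimethoxy-N-methylpropanamide | CON(C)C(=O)CC(OC)OC | intermediate
10 | (6E,8E,10S)-1,1-dimethoxy-8,10-dimethyldodeca-6,8-dien-4-yn-3-one | CC[C@H](C)/C=C(C)/C=C/C#CC(=O)CC(OC)OC | intermediate
11 | triethyl 2-chloro-2-phosphonoacetate | CCOC(=O)C(Cl)P(=O)(OCC)OCC | starting material
12 | ethyl (6E,8E,10S)-2-chloro-3-(2,2-dimethoxyethyl)-8,10-dimethyldodeca-2,6,8-trien-4-ynoate (2E/2Z mixture) | CC[C@H](C)/C=C(C)/C=C/C#CC(CC(OC)OC)=C(Cl)C(=O)OCC | intermediate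
13 | potassium (6E,8E,10S)-2-chloro-3-(2,2-dimethoxyethyl)-8,10-dimethyldodeca-2,6,8-trien-4-ynoate | CC[C@H](C)/C=C(C)/C=C/C#CC(CC(OC)OC)=C(Cl)C(=O)[O-].[K+] | intermediate
14 | (S)-3-hydroxybutanoic acid | C[C@H](O)CC(=O)O | starting material
15 | tert-butyldimethylsilyl (S)-3-(tert-butyldimethylsilyloxy)butanoate | C[C@H](O[Si](C)(C)C(C)(C)C)CC(=O)O[Si](C)(C)C(C)(C)C | intermediate
16 | (S)-3-(tert-butyldimethylsilyloxy)butanoic acid | C[C@H](O[Si](C)(C)C(C)(C)C)CC(=O)O | intermediate
17 | α-angelica lactone (5-methylfuran-2(3H)-one) | CC1=CCC(=O)O1 | starting material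
18 | (S)-3-(tert-butyldimethylsilyloxy)butanoyl chloride | C[C@H](O[Si](C)(C)C(C)(C)C)CC(=O)Cl | intermediate
19 | 5-methylfuran-2-yl (S)-3-(tert-butyldimethylsilyloxy)butanoate | C[C@H](O[Si](C)(C)C(C)(C)C)CC(=O)Oc1ccc(C)o1 | intermediate
20 | 3-[(3S)-3-(tert-butyldimethylsilyloxy)butanoyl]-5-methylfuran-2(3H)-one, drawn as the 2-hydroxyfuran tautomer | Cc1cc(C(=O)C[C@H](C)O[Si](C)(C)C(C)(C)C)c(O)o1 | intermediate
21 | (6E,8E,10S)-2-chloro-3-(2,2-dimethoxyethyl)-8,10-dimethyldodeca-2,6,8-trien-4-ynoyl chloride | CC[C@H](C)/C=C(C)/C=C/C#CC(CC(OC)OC)=C(Cl)C(Cl)=O | intermediate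
22 | 3-[(3S)-3-(tert-butyldimethylsilyloxy)butanoyl]-5-methylfuran-2-yl (6E,8E,10S)-2-chloro-3-(2,2-dimethoxyethyl)-8,10-dimethyldodeca-2,6,8-trien-4-ynoate | CC[C@H](C)/C=C(C)/C=C/C#CC(CC(OC)OC)=C(Cl)C(=O)Oc1oc(C)cc1C(=O)C[C@H](C)O[Si](C)(C)C(C)(C)C | intermediate
23 | (5S)-3-[(3S)-3-(tert-butyldimethylsilyloxy)butanoyl]-5-[(6E,8E,10S)-2-chloro-3-(2,2-dimethoxyethyl)-8,10-dimethyldodeca-2,6,8-trien-4-ynoyl]-5-methylfuran-2(5H)-one | CC[C@H](C)/C=C(C)/C=C/C#CC(CC(OC)OC)=C(Cl)C(=O)[C@@]1(C)OC(=O)C(C(=O)C[C@H](C)O[Si](C)(C)C(C)(C)C)=C1 | intermediate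
24 | (3aR,7aS)-3-[(3S)-3-(tert-butyldimethylsilyloxy)butanoyl]-6-chloro-4-(dimethoxymethyl)-5-[(3E,5E,7S)-5,7-dimethylnona-3,5-dien-1-yn-1-yl]-7a-methyl-3a,4-dihydro-1-benzofuran-2,7(3H,7aH)-dione (epimers at C3 and C4) | CC[C@H](C)/C=C(C)/C=C/C#CC1=C(Cl)C(=O)[C@@]2(C)OC(=O)C(C(=O)C[C@H](C)O[Si](C)(C)C(C)(C)C)[C@H]2C1C(OC)OC | intermediate
25 | (3aS,7aS)-6-chloro-5-[(3E,5E,7S)-5,7-dimethylnona-3,5-dien-1-yn-1-yl]-3-[(3S)-3-hydroxybutanoyl]-4-(hydroxymethylidene)-7a-methyl-3a,4-dihydro-1-benzofuran-2,7(3H,7aH)-dione | CC[C@H](C)/C=C(C)/C=C/C#CC1=C(Cl)C(=O)[C@@]2(C)OC(=O)C(C(=O)C[C@H](C)O)[C@H]2C1=CO | intermediate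
26 | hydroxy γ-lactone: the target skeleton (7S,8S) in which C2′ is still esterified to O7, a 7,8-cis-fused 3-[(3S)-3-hydroxybutanoyl]-γ-butyrolactone | CC[C@H](C)/C=C(C)/C=C/C1=CC2=C(Cl)C(=O)[C@@]3(C)OC(=O)C(C(=O)C[C@H](C)O)[C@H]3C2=CO1 | intermediate
27 | (7S,8S)-5-chloro-3-[(1E,3E,5S)-3,5-dimethylhepta-1,3-dien-1-yl]-7-hydroxy-7-methyl-8-[(3R,6S)-6-methyl-2,4-dioxooxan-3-yl]-7,8-dihydro-6H-isochromen-6-one | CC[C@H](C)/C=C(C)/C=C/C1=CC2=C(Cl)C(=O)[C@@](C)(O)[C@@H]([C@@H]3C(=O)C[C@H](C)OC3=O)C2=CO1 | target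

**Count.** Total steps: 10. Longest linear sequence: 7 steps (steps 1, 2, 4, 5, 6, 9, 10).

**Steps most likely to fail**

Step 9 (Proposed new method). The acyl transfer may stop at oxygen or at the central α-carbon and never reach the γ-carbon. The furanolate may add in conjugate fashion to the enyne terminus of the acyl cation. Facial control by the catalyst may also be poor. The fallback is stepwise, uses known reaction types, sets out from ester 12 and lactone 17, and comes back to the route at 24. Ester 12 is reduced with iBu2AlH (CH2Cl2, −78 °C) to (6E,8E,10S)-2-chloro-3-(2,2-dimethoxyethyl)-8,10-dimethyldodeca-2,6,8-trien-4-yn-1-ol F1, which MnO2 oxidises to (6E,8E,10S)-2-chloro-3-(2,2-dimethoxyethyl)-8,10-dimethyldodeca-2,6,8-trien-4-ynal F2. Base-catalysed direct vinylogous aldol addition of 17 through its γ-carbon (1,5,7-triazabicyclo[4.4.0]dec-5-ene, THF, −40 °C) gives 5-[(6E,8E,10S)-2-chloro-3-(2,2-dimethoxyethyl)-1-hydroxy-8,10-dimethyldodeca-2,6,8-trien-4-yn-1-yl]-5-methylfuran-2(5H)-one F3. Dess–Martin oxidation gives 5-[(6E,8E,10S)-2-chloro-3-(2,2-dimethoxyethyl)-8,10-dimethyldodeca-2,6,8-trien-4-ynoyl]-5-methylfuran-2(5H)-one F4. DBU (CH2Cl2, rt) closes the carbocycle by intramolecular vinylogous Michael addition to cis-6-chloro-4-(dimethoxymethyl)-5-[(3E,5E,7S)-5,7-dimethylnona-3,5-dien-1-yn-1-yl]-7a-methyl-3a,4-dihydro-1-benzofuran-2,7(3H,7aH)-dione F5, formed as both antipodes of the core. C-Acylation of its lithium enolate (LiN(SiMe3)2, THF, −78 °C) with acid chloride 18 should give 24 together with the (3aS,7aR) core diastereomer of 24 F6, and the two are separated by chromatography.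

Step 10. Ring closure by oxygen may go 5-exo instead of 6-endo, the lactone transposition may stall, or base may reopen the C8–C8a bond by retro-Michael reaction and erode C8. The fallback separates the events, sets out from 24, and comes back at 26 and then 27. Mild acetal hydrolysis (PPTS, acetone/H2O) keeps the silyl ether and gives (3aS,7aS)-3-[(3S)-3-(tert-butyldimethylsilyloxy)butanoyl]-6-chloro-5-[(3E,5E,7S)-5,7-dimethylnona-3,5-dien-1-yn-1-yl]-4-(hydroxymethylidene)-7a-methyl-3a,4-dihydro-1-benzofuran-2,7(3H,7aH)-dione F7. AgOTf (5 mol%, CH2Cl2) closes the pyran by π-acid 6-endo-dig cycloisomerisation, as for 2-alkynyl aryl aldehydes, to give the tert-butyldimethylsilyl ether of 26 F8. HF·pyridine (THF) then gives 26. Heating 26 in toluene at 90 °C without base should transpose the lactone through the acylketene that a tertiary-alkyl β-keto ester releases, captured by the C6′ hydroxyl, to give 27.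

Step 5. The phosphonate anion may add in conjugate fashion to the ynone, or may enolise it with loss of methanol from the β-keto acetal. The fallback builds the tetrasubstituted alkene by cross-coupling, sets out from 8 and 7, and comes back at 12. Crossed Claisen condensation of 8 with the lithium enolate of ethyl acetate (LiN(iPr)2, THF, −78 °C) gives ethyl 5,5-dimethoxy-3-oxopentanoate F9. N-Chlorosuccinimide gives ethyl 2-chloro-5,5-dimethoxy-3-oxopentanoate F10. Tf2O with iPr2NEt gives ethyl 2-chloro-5,5-dimethoxy-3-(trifluoromethylsulfonyloxy)pent-2-enoate F11. Sonogashira coupling of F11 with 7 (Pd(PPh3)4, CuI, Et3N, THF) gives 12.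

**Further compounds**
F1 | step 9 | (6E,8E,10S)-2-chloro-3-(2,2-dimethoxyethyl)-8,10-dimethyldodeca-2,6,8-trien-4-yn-1-ol | CC[C@H](C)/C=C(C)/C=C/C#CC(CC(OC)OC)=C(Cl)CO
F2 | step 9 | (6E,8E,10S)-2-chloro-3-(2,2-dimethoxyethyl)-8,10-dimethyldodeca-2,6,8-trien-4-ynal | CC[C@H](C)/C=C(C)/C=C/C#CC(CC(OC)OC)=C(Cl)C=O
F3 | step 9 | 5-[(6E,8E,10S)-2-chloro-3-(2,2-dimethoxyethyl)-1-hydroxy-8,10-dimethyldodeca-2,6,8-trien-4-yn-1-yl]-5-methylfuran-2(5H)-one | CC[C@H](C)/C=C(C)/C=C/C#CC(CC(OC)OC)=C(Cl)C(O)C1(C)OC(=O)C=C1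
F4 | step 9 | 5-[(6E,8E,10S)-2-chloro-3-(2,2-dimethoxyethyl)-8,10-dimethyldodeca-2,6,8-trien-4-ynoyl]-5-methylfuran-2(5H)-one | CC[C@H](C)/C=C(C)/C=C/C#CC(CC(OC)OC)=C(Cl)C(=O)C1(C)OC(=O)C=C1
F5 | step 9 | cis-6-chloro-4-(dimethoxymethyl)-5-[(3E,5E,7S)-5,7-dimethylnona-3,5-dien-1-yn-1-yl]-7a-methyl-3a,4-dihydro-1-benzofuran-2,7(3H,7aH)-dione | CC[C@H](C)/C=C(C)/C=C/C#CC1=C(Cl)C(=O)C2(C)OC(=O)CC2C1C(OC)OC
F6 | step 9 | (3aS,7aR) core diastereomer of 24 | CC[C@H](C)/C=C(C)/C=C/C#CC1=C(Cl)C(=O)[C@]2(C)OC(=O)C(C(=O)C[C@H](C)O[Si](C)(C)C(C)(C)C)[C@@H]2C1C(OC)OC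
F7 | step 10 | (3aS,7aS)-3-[(3S)-3-(tert-butyldimethylsilyloxy)butanoyl]-6-chloro-5-[(3E,5E,7S)-5,7-dimethylnona-3,5-dien-1-yn-1-yl]-4-(hydroxymethylidene)-7a-methyl-3a,4-dihydro-1-benzofuran-2,7(3H,7aH)-dione | CC[C@H](C)/C=C(C)/C=C/C#CC1=C(Cl)C(=O)[C@@]2(C)OC(=O)C(C(=O)C[C@H](C)O[Si](C)(C)C(C)(C)C)[C@H]2C1=CO
F8 | step 10 | tert-butyldimethylsilyl ether of 26 | CC[C@H](C)/C=C(C)/C=C/C1=CC2=C(Cl)C(=O)[C@@]3(C)OC(=O)C(C(=O)C[C@H](C)O[Si](C)(C)C(C)(C)C)[C@H]3C2=CO1
F9 | step 5 | ethyl 5,5-dimethoxy-3-oxopentanoate | CCOC(=O)CC(=O)CC(OC)OC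
F10 | step 5 | ethyl 2-chloro-5,5-dimethoxy-3-oxopentanoate | CCOC(=O)C(Cl)C(=O)CC(OC)OC
F11 | step 5 | ethyl 2-chloro-5,5-dimethoxy-3-(trifluoromethylsulfonyloxy)pent-2-enoate | CCOC(=O)C(Cl)=C(CC(OC)OC)OS(=O)(=O)C(F)(F)F
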